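**Plan**
1. Retrosynthesis: the benzyl and isopropyl ethers come off last; the pyranone is cut at O1–C2 and C2–C3, leaving a 2-hydroxydeoxybenzoin and a one-carbon unit.
2. Ring A is cut at C4a–C8a. Its four contiguous oxygen-bearing carbons C6, C7, C8 and C8a are the four ring carbons of a squarate ester, C5 and C4a are the two carbons of an E-alkenyl group, and only the carbinol oxygen (O6) is methylated.
3. The alkenyl unit carries C4 as a dioxolane and C3 with ring B as a benzylic side chain; it is cut at C4–C4a (acetylide plus Weinreb amide) and at C3–C4 (one-carbon homologation of the ring-B aldehyde).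
4. Forward order: ring-B aldehyde → arylacetic Weinreb amide → alkynyl ketal → E-vinyl iodide → squarate adduct → ring A (step 10) → ring C (step 12) → deprotection.
5. Stereochemistry: the target is achiral; the only requirement is the E-alkene (syn hydrozirconation), and the racemic carbinol centre of the cyclobutenone is erased on aromatisation.

Key step: step 10

Remark: the target has no stereocentre, stereogenic axis or stereogenic double bond, so the "single enantiomer" is the achiral compound itself and no absolute stereocontrol is needed.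

Step 1
Reactants: 1 phenol aldehyde 3-hydroxy-4,5-dimethoxybenzaldehyde
Product: 2 benzyl ether 3-(benzyloxy)-4,5-dimethoxybenzaldehyde
Conditions: BnBr, K2CO3, DMF, rt
Reagents that add atoms: benzyl bromide, BrCc1ccccc1
Why: Williamson ether synthesis on the phenoxide gives a benzyl ether that should withstand every base, organometallic and mild acid used before the last step.

Step 2
Reactants: 2 benzyl ether 3-(benzyloxy)-4,5-dimethoxybenzaldehyde
Product: 4 nitrile [3-(benzyloxy)-4,5-dimethoxyphenyl]acetonitrile, via tosylvinyl formamide 3 (not isolated)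
Conditions: TosMIC, t-BuOK, DME, −40 °C; then MeOH, reflux
Reagents that add atoms: tosylmethyl isocyanide, Cc1ccc(cc1)S(=O)(=O)C[N+]#[C-]
Why: van Leusen reductive cyanation, in which the TosMIC anion adds to the aldehyde, the oxazoline adduct opens to N-formyl enamine 3 under aprotic conditions (suppressing oxazole formation), and methanolysis expels methyl formate and sulfinate to leave the nitrile one carbon longer.

Step 3
Reactants: 4 nitrile [3-(benzyloxy)-4,5-dimethoxyphenyl]acetonitrile
Product: 6 acid [3-(benzyloxy)-4,5-dimethoxyphenyl]acetic acid, via primary amide 5 (not isolated)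
Conditions: NaOH, EtOH–H2O, reflux; then aq HCl
Reagents that add atoms: water, O; sodium hydroxide, [Na+].[OH-]
Why: Base hydrolysis of the nitrile through the amide to the carboxylate, to which aryl benzyl and methyl ethers are inert.

Step 4
Reactants: 6 acid [3-(benzyloxy)-4,5-dimethoxyphenyl]acetic acid
Product: 8 Weinreb amide 2-[3-(benzyloxy)-4,5-dimethoxyphenyl]-N-methoxy-N-methylacetamide, via acyl imidazolide 7 (not isolated)
Conditions: CDI, CH2Cl2, rt; then MeNHOMe·HCl, rt
Reagents that add atoms: N,O-dimethylhydroxylamine hydrochloride, CNOC.Cl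
Why: Amide coupling through the acyl imidazolide, a neutral activation that avoids the ketene pathway open to arylacetyl chlorides.

Step 5
Reactants: 8 Weinreb amide 2-[3-(benzyloxy)-4,5-dimethoxyphenyl]-N-methoxy-N-methylacetamide; 9 trimethylsilylacetylene
Product: 12 silyl ynone 1-[3-(benzyloxy)-4,5-dimethoxyphenyl]-4-(trimethylsilyl)but-3-yn-2-one, via lithium silylacetylide 10 (not isolated), via tetrahedral lithium adduct 11 (not isolated)
Conditions: 9, n-BuLi, THF, −78 °C; then 8, −78 → −20 °C; cold 1 M HCl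
Reagents that add atoms: none
Why: Weinreb ketone synthesis, in which the weakly basic acetylide adds once because chelate 11 persists until the cold acidic quench, which also protonates the released hydroxylamine before it can add to the ynone.

Step 6
Reactants: 12 silyl ynone 1-[3-(benzyloxy)-4,5-dimethoxyphenyl]-4-(trimethylsilyl)but-3-yn-2-one
Product: 13 silylalkynyl ketal 2-[3-(benzyloxy)-4,5-dimethoxybenzyl]-2-[(trimethylsilyl)ethynyl]-1,3-dioxolane
Conditions: TMSOCH2CH2OTMS, TMSOTf (cat.), CH2Cl2, −78 → −20 °C; pyridine quench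
Reagents that add atoms: 1,2-bis(trimethylsilyloxy)ethane, C[Si](C)(C)OCCO[Si](C)(C)C
Why: Silyl-triflate-catalysed ketalisation with the bis-silyl glycol, driven by hexamethyldisiloxane formation at low temperature under aprotic conditions, so that neither conjugate addition to the silyl-capped ynone nor enolisation of the benzylic methylene should compete.

Step 7
Reactants: 13 silylalkynyl ketal 2-[3-(benzyloxy)-4,5-dimethoxybenzyl]-2-[(trimethylsilyl)ethynyl]-1,3-dioxolane
Product: 14 alkynyl ketal 2-[3-(benzyloxy)-4,5-dimethoxybenzyl]-2-ethynyl-1,3-dioxolane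
Conditions: K2CO3, MeOH, rt
Reagents that add atoms: none
Why: Methoxide-induced protodesilylation of the alkynylsilane, under which the ketal and the ethers are stable.

Step 8
Reactants: 14 alkynyl ketal 2-[3-(benzyloxy)-4,5-dimethoxybenzyl]-2-ethynyl-1,3-dioxolane
Product: 16 vinyl iodide 2-[3-(benzyloxy)-4,5-dimethoxybenzyl]-2-[(E)-2-iodoethenyl]-1,3-dioxolane, via alkenylzirconocene chloride 15 (not isolated)
Conditions: Cp2Zr(H)Cl, THF, rt; then I2, 0 °C
Reagents that add atoms: iodine, II
Why: Schwartz hydrozirconation–iodination, in which syn addition of Zr–H places the metal on the terminal carbon away from the quaternary ketal centre and iodinolysis with retention should give the E-iodoalkene only.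

Step 9
Reactants: 16 vinyl iodide 2-[3-(benzyloxy)-4,5-dimethoxybenzyl]-2-[(E)-2-iodoethenyl]-1,3-dioxolane; 17 diisopropyl squarate
Product: 20 cyclobutenone rac-4-[(E)-2-{2-[3-(benzyloxy)-4,5-dimethoxybenzyl]-1,3-dioxolan-2-yl}ethenyl]-4-methoxy-2,3-diisopropoxycyclobut-2-en-1-one, via vinyllithium 18 (not isolated), via lithium alkoxide 19 (not isolated)
Conditions: t-BuLi (2 equiv), Et2O, −78 °C; then 17, THF, −78 °C; then MeOTf (excess), −78 → 0 °C
Reagents that add atoms: methyl trifluoromethanesulfonate, COS(=O)(=O)C(F)(F)F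
Why: Iodine–lithium exchange with retention of the E geometry, 1,2-addition of 18 to one of the two equivalent carbonyl groups of the symmetric squarate, and O-methylation of the tertiary alkoxide in the flask by the hard electrophile methyl triflate; the new carbinol centre forms as a racemate, which is immaterial because step 10 destroys it.

Step 10
Reactants: 20 cyclobutenone rac-4-[(E)-2-{2-[3-(benzyloxy)-4,5-dimethoxybenzyl]-1,3-dioxolan-2-yl}ethenyl]-4-methoxy-2,3-diisopropoxycyclobut-2-en-1-one
Product: 23 phenol 6-{2-[3-(benzyloxy)-4,5-dimethoxybenzyl]-1,3-dioxolan-2-yl}-4-methoxy-2,3-diisopropoxyphenol, via dienylketene 21 (not isolated), via cyclohexadienone 22 (not isolated)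
Conditions: PhMe (dilute, degassed), 110 °C, Ar
Reagents that add atoms: none
Why: Heating opens the cyclobutenone by conrotatory 4π electrocyclic cleavage of the C1–C4 bond to dienylketene 21, whose ketene carbon (future C8a) and distal alkene carbon (future C4a) join in a thermal disrotatory 6π electrocyclisation that closes the six-membered carbocycle as cyclohexa-2,4-dienone 22, and enolisation aromatises it to phenol 23. The closest known reaction type is the thermal ring expansion of squarate-derived 4-alkenyl-4-alkoxycyclobutenones to polyoxygenated phenols (Moore rearrangement). No stereocentre is created: the racemic carbinol centre of 20 and the sp3 centre of 22 are both erased. The step needs torquoselective ring opening, which the 4-methoxy donor secures by rotating outward and so turning the alkenyl group inward beside the ketene, while the E-alkene keeps the bulky ketal carbon on the outside of the closing triene. Regiochemistry follows from connectivity alone: the carbinol carbon becomes C6 with its methyl ether in place, the two isopropoxy carbons become C7 and C8, and the ketene oxygen becomes the free C8a phenol that later serves as O1.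

Step 11
Reactants: 23 phenol 6-{2-[3-(benzyloxy)-4,5-dimethoxybenzyl]-1,3-dioxolan-2-yl}-4-methoxy-2,3-diisopropoxyphenol
Product: 24 deoxybenzoin 2-[3-(benzyloxy)-4,5-dimethoxyphenyl]-1-(2-hydroxy-3,4-diisopropoxy-5-methoxyphenyl)ethan-1-one
Conditions: 1 M HCl, THF, rt
Reagents that add atoms: water, O
Why: Acid-catalysed ketal hydrolysis, helped by the electron-rich aryl group that stabilises the oxocarbenium ion and by the hydrogen bond from the ortho-phenol to the new ketone, under conditions too mild to touch any ether.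

Step 12
Reactants: 24 deoxybenzoin 2-[3-(benzyloxy)-4,5-dimethoxyphenyl]-1-(2-hydroxy-3,4-diisopropoxy-5-methoxyphenyl)ethan-1-one
Product: 26 protected isoflavone 3-[3-(benzyloxy)-4,5-dimethoxyphenyl]-6-methoxy-7,8-diisopropoxy-4H-chromen-4-one, via enaminone 25 (not isolated)
Conditions: Me2NCH(OMe)2, PhMe, 100 °C
Reagents that add atoms: N,N-dimethylformamide dimethyl acetal, CN(C)C(OC)OC
Why: Standard isoflavone construction from a 2-hydroxydeoxybenzoin, in which the activated methylene condenses with the amide acetal to enaminone 25 and the phenol closes the pyranone by 6-endo conjugate addition–elimination of dimethylamine, installing C2.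

Step 13
Reactants: 26 protected isoflavone 3-[3-(benzyloxy)-4,5-dimethoxyphenyl]-6-methoxy-7,8-diisopropoxy-4H-chromen-4-one
Product: 28 target 7,8-dihydroxy-3-(3-hydroxy-4,5-dimethoxyphenyl)-6-methoxy-4H-chromen-4-one, via chloroborate ester 27 (not isolated)
Conditions: BCl3, C6HMe5, CH2Cl2, −78 → 0 °C; then H2O
Reagents that add atoms: none
Why: Lewis-acid ether cleavage, in which boron trichloride removes the benzyl group at −78 °C (its cation being captured by pentamethylbenzene) and the two vicinal secondary isopropyl groups on warming to 0 °C, whereas the primary methyl ethers, none of which lies ortho or peri to the carbonyl, should persist at this temperature, and aqueous work-up hydrolyses borate 27 to the three free hydroxyls.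

**Compound list**
```
1 | 3-hydroxy-4,5-dimethoxybenzaldehyde | COc1cc(C=O)cc(O)c1OC | starting material
2 | 3-(benzyloxy)-4,5-dimethoxybenzaldehyde | COc1cc(C=O)cc(OCc2ccccc2)c1OC | intermediate
3 | N-{2-[3-(benzyloxy)-4,5-dimethoxyphenyl]-1-[(4-methylphenyl)sulfonyl]ethenyl}formamide (alkene geometry not defined; not isolated) | O=CNC(=Cc1cc(OCc2ccccc2)c(OC)c(OC)c1)S(=O)(=O)c1ccc(C)cc1 | intermediate
4 | [3-(benzyloxy)-4,5-dimethoxyphenyl]acetonitrile | COc1cc(CC#N)cc(OCc2ccccc2)c1OC | intermediate
5 | 2-[3-(benzyloxy)-4,5-dimethoxyphenyl]acetamide (not isolated) | COc1cc(CC(N)=O)cc(OCc2ccccc2)c1OC | intermediate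
6 | [3-(benzyloxy)-4,5-dimethoxyphenyl]acetic acid | COc1cc(CC(=O)O)cc(OCc2ccccc2)c1OC | intermediate
7 | 2-[3-(benzyloxy)-4,5-dimethoxyphenyl]-1-(1H-imidazol-1-yl)ethan-1-one (not isolated) | COc1cc(CC(=O)n2ccnc2)cc(OCc2ccccc2)c1OC | intermediate
8 | 2-[3-(benzyloxy)-4,5-dimethoxyphenyl]-N-methoxy-N-methylacetamide | COc1cc(CC(=O)N(C)OC)cc(OCc2ccccc2)c1OC | intermediate
9 | trimethylsilylacetylene (ethynyltrimethylsilane) | C#C[Si](C)(C)C | starting material
10 | lithium (trimethylsilyl)acetylide (not isolated) | [Li]C#C[Si](C)(C)C | intermediate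
11 | racemic lithium 1-[3-(benzyloxy)-4,5-dimethoxyphenyl]-2-[methoxy(methyl)amino]-4-(trimethylsilyl)but-3-yn-2-olate (not isolated) | CON(C)C(O[Li])(Cc1cc(OCc2ccccc2)c(OC)c(OC)c1)C#C[Si](C)(C)C | intermediate
12 | 1-[3-(benzyloxy)-4,5-dimethoxyphenyl]-4-(trimethylsilyl)but-3-yn-2-one | COc1cc(CC(=O)C#C[Si](C)(C)C)cc(OCc2ccccc2)c1OC | intermediate
13 | 2-[3-(benzyloxy)-4,5-dimethoxybenzyl]-2-[(trimethylsilyl)ethynyl]-1,3-dioxolane | COc1cc(CC2(C#C[Si](C)(C)C)OCCO2)cc(OCc2ccccc2)c1OC | intermediate
14 | 2-[3-(benzyloxy)-4,5-dimethoxybenzyl]-2-ethynyl-1,3-dioxolane | COc1cc(CC2(C#C)OCCO2)cc(OCc2ccccc2)c1OC | intermediate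
15 | chloro[(E)-2-{2-[3-(benzyloxy)-4,5-dimethoxybenzyl]-1,3-dioxolan-2-yl}ethenyl]bis(cyclopentadienyl)zirconium (not isolated; cyclopentadienyl rings drawn sigma-bonded) | Cl[Zr](/C=C/C1(Cc2cc(OCc3ccccc3)c(OC)c(OC)c2)OCCO1)(C1C=CC=C1)C1C=CC=C1 | intermediate
16 | 2-[3-(benzyloxy)-4,5-dimethoxybenzyl]-2-[(E)-2-iodoethenyl]-1,3-dioxolane | I/C=C/C1(Cc2cc(OCc3ccccc3)c(OC)c(OC)c2)OCCO1 | intermediate
17 | diisopropyl squarate (3,4-diisopropoxycyclobut-3-ene-1,2-dione) | CC(C)OC1=C(OC(C)C)C(=O)C1=O | starting material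
18 | (E)-2-{2-[3-(benzyloxy)-4,5-dimethoxybenzyl]-1,3-dioxolan-2-yl}ethenyllithium (not isolated) | [Li]/C=C/C1(Cc2cc(OCc3ccccc3)c(OC)c(OC)c2)OCCO1 | intermediate
19 | racemic lithium 1-[(E)-2-{2-[3-(benzyloxy)-4,5-dimethoxybenzyl]-1,3-dioxolan-2-yl}ethenyl]-2,3-diisopropoxy-4-oxocyclobut-2-en-1-olate (not isolated) | [Li]OC1(/C=C/C2(Cc3cc(OCc4ccccc4)c(OC)c(OC)c3)OCCO2)C(=O)C(OC(C)C)=C1OC(C)C | intermediate
20 | racemic 4-[(E)-2-{2-[3-(benzyloxy)-4,5-dimethoxybenzyl]-1,3-dioxolan-2-yl}ethenyl]-4-methoxy-2,3-diisopropoxycyclobut-2-en-1-one | COC1(/C=C/C2(Cc3cc(OCc4ccccc4)c(OC)c(OC)c3)OCCO2)C(=O)C(OC(C)C)=C1OC(C)C | intermediate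
21 | (3Z,5E)-6-{2-[3-(benzyloxy)-4,5-dimethoxybenzyl]-1,3-dioxolan-2-yl}-4-methoxy-2,3-diisopropoxyhexa-1,3,5-trien-1-one, the dienylketene (not isolated) | O=C=C(OC(C)C)/C(OC(C)C)=C(OC)\C=C\C1(Cc2cc(OCc3ccccc3)c(OC)c(OC)c2)OCCO1 | intermediate
22 | racemic 6-{2-[3-(benzyloxy)-4,5-dimethoxybenzyl]-1,3-dioxolan-2-yl}-4-methoxy-2,3-diisopropoxycyclohexa-2,4-dien-1-one (not isolated) | O=C1C(OC(C)C)=C(OC(C)C)C(OC)=CC1C2(Cc3cc(OCc4ccccc4)c(OC)c(OC)c3)OCCO2 | intermediate
23 | 6-{2-[3-(benzyloxy)-4,5-dimethoxybenzyl]-1,3-dioxolan-2-yl}-4-methoxy-2,3-diisopropoxyphenol | CC(C)Oc1c(O)c(C2(Cc3cc(OCc4ccccc4)c(OC)c(OC)c3)OCCO2)cc(OC)c1OC(C)C | intermediate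
24 | 2-[3-(benzyloxy)-4,5-dimethoxyphenyl]-1-(2-hydroxy-3,4-diisopropoxy-5-methoxyphenyl)ethan-1-one | CC(C)Oc1c(O)c(C(=O)Cc2cc(OCc3ccccc3)c(OC)c(OC)c2)cc(OC)c1OC(C)C | intermediate
25 | 2-[3-(benzyloxy)-4,5-dimethoxyphenyl]-3-(dimethylamino)-1-(2-hydroxy-3,4-diisopropoxy-5-methoxyphenyl)prop-2-en-1-one (alkene geometry not defined; not isolated) | CN(C)C=C(C(=O)c1cc(OC)c(OC(C)C)c(OC(C)C)c1O)c1cc(OCc2ccccc2)c(OC)c(OC)c1 | intermediate
26 | 3-[3-(benzyloxy)-4,5-dimethoxyphenyl]-6-methoxy-7,8-diisopropoxy-4H-chromen-4-one | COc1cc2c(=O)c(-c3cc(OCc4ccccc4)c(OC)c(OC)c3)coc2c(OC(C)C)c1OC(C)C | intermediate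
27 | chloroborate ester of the target, drawn in its simplest form: 7,8-O-chloroboranediyl on ring A and 3'-O-dichloroboryl on ring B (not isolated) | COc1cc2c(=O)c(-c3cc(OB(Cl)Cl)c(OC)c(OC)c3)coc2c2OB(Cl)Oc12 | intermediate
28 | 7,8-dihydroxy-3-(3-hydroxy-4,5-dimethoxyphenyl)-6-methoxy-4H-chromen-4-one (CNP0115098.0) | COc1cc2c(=O)c(-c3cc(O)c(OC)c(OC)c3)coc2c(O)c1O | target
```

**Totals**
Total step count: 13. Longest linear sequence: 13 steps (1 to 28); 9 and 17 enter as purchased materials.

**Steps most likely to fail**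

Step 9. The charged tertiary alkoxide may undergo alkoxide-accelerated ring opening, or stay partly unmethylated, while the mixture warms; surplus tert-butyllithium may also add to the squarate. The fallback sets out from 16 and 17 and separates C–C bond formation from etherification. Adduct 19 is protonated at −78 °C with aqueous NH4Cl and isolated as the free carbinol, racemic 4-[(E)-2-{2-[3-(benzyloxy)-4,5-dimethoxybenzyl]-1,3-dioxolan-2-yl}ethenyl]-4-hydroxy-2,3-diisopropoxycyclobut-2-en-1-one F1 in neutral form. Carbinol F1 is then O-methylated with iodomethane over silver(I) oxide and K2CO3 in acetonitrile at room temperature, which returns to the route at 20.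

Step 10. The 6π closure of the dienylketene, which carries a quaternary ketal carbon at its terminus, may be slow enough for ketene dimerisation or capture by the product phenol, and the electron-rich phenol may oxidise at 110 °C. The fallback sets out from 14 and 17 and closes the same C4a–C8a bond from an alkyne instead of an alkene. Compound 14 is deprotonated (n-BuLi, THF, −78 °C) to the lithium acetylide ({2-[3-(benzyloxy)-4,5-dimethoxybenzyl]-1,3-dioxolan-2-yl}ethynyl)lithium F2 and acetylide F2 then adds to 17; an NH4Cl quench should give the carbinol racemic 4-({2-[3-(benzyloxy)-4,5-dimethoxybenzyl]-1,3-dioxolan-2-yl}ethynyl)-4-hydroxy-2,3-diisopropoxycyclobut-2-en-1-one F3 as an isolable solid or oil. Heating F3 in p-xylene at 138 °C should give 5-{2-[3-(benzyloxy)-4,5-dimethoxybenzyl]-1,3-dioxolan-2-yl}-2,3-diisopropoxy-1,4-benzoquinone F4 by ketene–alkyne cyclisation to a diradical and hydrogen transfer; the quinone is robust, and the linear alkyne is less hindered than the alkene. Sodium dithionite reduces F4 to the hydroquinone 2-{2-[3-(benzyloxy)-4,5-dimethoxybenzyl]-1,3-dioxolan-2-yl}-5,6-diisopropoxybenzene-1,4-diol F5 and the ketal of F5 is removed with 1 M HCl in THF to give 2-[3-(benzyloxy)-4,5-dimethoxyphenyl]-1-(2,5-dihydroxy-3,4-diisopropoxyphenyl)ethan-1-one F6 as the dihydroxy ketone. Treating F6 with MeI and K2CO3 in acetone under argon should methylate only the C5 hydroxyl, because the C2 hydroxyl is held in a hydrogen bond to the ketone; this returns to the route at 24.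

Step 13. Released benzyl cations may alkylate the electron-rich rings, and warming to finish the isopropyl ethers may cost a methyl ether next to a boron-bound oxygen (the hindered 4'-OMe or the 6-OMe). The fallback sets out from 26 and splits the deprotection by mechanism. Hydrogenolysis (H2, Pd/C, EtOAc, rt) removes the benzyl ether without forming any cation and should give the free 3'-phenol 3-(3-hydroxy-4,5-dimethoxyphenyl)-6-methoxy-7,8-diisopropoxy-4H-chromen-4-one F7 as an isolated intermediate. Phenol F7 is then treated with boron trichloride, needed now only for the two vicinal isopropyl ethers, in CH2Cl2 at −78 to −20 °C, which returns to the route at 28.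

**Further compounds**
```
F1 | step 9 | racemic 4-[(E)-2-{2-[3-(benzyloxy)-4,5-dimethoxybenzyl]-1,3-dioxolan-2-yl}ethenyl]-4-hydroxy-2,3-diisopropoxycyclobut-2-en-1-one | OC1(/C=C/C2(Cc3cc(OCc4ccccc4)c(OC)c(OC)c3)OCCO2)C(=O)C(OC(C)C)=C1OC(C)C
F2 | step 10 | lithium acetylide of 14, ({2-[3-(benzyloxy)-4,5-dimethoxybenzyl]-1,3-dioxolan-2-yl}ethynyl)lithium | [Li]C#CC1(Cc2cc(OCc3ccccc3)c(OC)c(OC)c2)OCCO1
F3 | step 10 | racemic 4-({2-[3-(benzyloxy)-4,5-dimethoxybenzyl]-1,3-dioxolan-2-yl}ethynyl)-4-hydroxy-2,3-diisopropoxycyclobut-2-en-1-one | OC1(C#CC2(Cc3cc(OCc4ccccc4)c(OC)c(OC)c3)OCCO2)C(=O)C(OC(C)C)=C1OC(C)C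
F4 | step 10 | 5-{2-[3-(benzyloxy)-4,5-dimethoxybenzyl]-1,3-dioxolan-2-yl}-2,3-diisopropoxy-1,4-benzoquinone | O=C1C=C(C2(Cc3cc(OCc4ccccc4)c(OC)c(OC)c3)OCCO2)C(=O)C(OC(C)C)=C1OC(C)C
F5 | step 10 | 2-{2-[3-(benzyloxy)-4,5-dimethoxybenzyl]-1,3-dioxolan-2-yl}-5,6-diisopropoxybenzene-1,4-diol | Oc1cc(C2(Cc3cc(OCc4ccccc4)c(OC)c(OC)c3)OCCO2)c(O)c(OC(C)C)c1OC(C)C
F6 | step 10 | 2-[3-(benzyloxy)-4,5-dimethoxyphenyl]-1-(2,5-dihydroxy-3,4-diisopropoxyphenyl)ethan-1-one | Oc1cc(C(=O)Cc2cc(OCc3ccccc3)c(OC)c(OC)c2)c(O)c(OC(C)C)c1OC(C)C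
F7 | step 13 | 3-(3-hydroxy-4,5-dimethoxyphenyl)-6-methoxy-7,8-diisopropoxy-4H-chromen-4-one | COc1cc2c(=O)c(-c3cc(O)c(OC)c(OC)c3)coc2c(OC(C)C)c1OC(C)C
```
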